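A closed, stirred vessel at constant volume holds free monomer, initiator and impurity, and you want the average chain length.

free monomer 2.7 M; initiator 3 mol%; impurity 30 mM; time 40 min

    free monomer + living end → monomer in chains + living end, rate k1*[living end]*[free monomer] (k1 = 1.1 L mol⁻¹ min⁻¹)
    free monomer + initiator → living end + monomer in chains (k2 = 0.23 L mol⁻¹ min⁻¹)
    2 initiator → spent initiator A (k3 = 29 L mol⁻¹ min⁻¹)
    initiator + impurity → spent initiator B (k4 = 530 L mol⁻¹ min⁻¹)

- for a step with 2 of a species take k times the square, and two of it per event
- the average divides the monomer in chains by the number of chains begun, living and dead together
- run time (flask): 40 min

- whether the average number of monomer units in a chain (chains begun, living or dead) reaches 20 by 40 min (yes / no)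
- average number of monomer units in a chain (chains begun, living or dead) at 40 min

The average is monomer in chains over chains begun, so you must count chains. There are two ways.

The first way is subtraction. You charge 81.0 mM of initiator and 30 mM of impurity. The impurity removes initiator at 15.9 min⁻¹ per initiator, faster than self-destruction at 4.70 min⁻¹, so let that step finish first. Counted that way, this leaves 51.0 mM. If each of these began a chain, the average at 40 min would be 47.3.

The second way compares rates. Per initiator, chain start runs at 0.621 min⁻¹, with free monomer held at its charge, and self-destruction runs at twice the self-destruction constant times [initiator]. They are equal at [initiator] = 10.7 mM. At any [initiator], the share going to chains is this crossover over the crossover plus [initiator]. Summing that share down from 51.0 mM gives the crossover times the natural logarithm of 5.77. This is the chain count, the concentration of chains begun from that initiator: 18.8 mM.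

The two ways part, and subtraction cheats. At 51.0 mM, self-destruction runs at 2.96 min⁻¹, faster than chain start.

So take the chain count. Free monomer then falls pseudo-first-order at 0.0206 min⁻¹. My reckoning has 56.2% of it reacted by 40 min, and an average of 80.9, above 20.

The forecast says yes and 80, “leaving only about 17 mM of chains begun”. Its count is about 17 mM, and mine is 18.8 mM.

The flask gives yes and 81.1. Its living end stands at 18.0 mM at 40.0 min, against the chain count of 18.8 mM. Now take a second flask, the same charge run for 20.0 min. The chain count gives 33.8% reacted and an average of 48.7. That run gives 47.6.

The constants belong to no real substance, and the outcome is calculated.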